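**Assumptions.** The rings are lettered A (trihydroxy acyl end), B (middle, methyl ether on O2) and C (free acid end), and the SMILES string is taken as the definition of the target. Methyl orsellinate (13) is taken to be a purchasable compound. LiTMP (lithium 2,2,6,6-tetramethylpiperidide, LiNC9H18) is used as a pre-formed THF solution.

## Analysis of the target

The target (20) is a linear tridepside: three benzene rings joined by two aryl ester bonds. It has no stereocentre, so the problem is one of regiochemistry and protecting-group order. Ring A is a 2,4,5-trihydroxy-6-methylbenzoyl unit, ring B a 2-methoxy-6-methylbenzoyl unit acylated on O4, and ring C an orsellinic acid unit with a free carboxyl, a free 2-hydroxyl and an acylated O4. Both ester carbonyls are flanked by two ortho substituents, so each ester must come from a hindered, electron-rich benzoic acid, and the finished aryl esters are labile to base and to phenoxide-mediated acyl transfer. Ring A is a hydroxyquinol that air oxidises once unmasked, and ring C is a β-resorcylic acid that loses CO2 on heating, so the last step has to be neutral and mild. The main difficulty is ring B: O2 must be a methyl ether and O4 the attachment point of ring A, whereas in an orsellinate the 4-hydroxyl is the one that reacts first. The strategy rests on the contiguous C6(CH3)–C1(CO2R)–C2(OCH3) array of ring B, with hydrogen at C3 and C5. Methyl and carboxyl on neighbouring carbons with an alkoxy group beside the carboxyl carbon is what nucleophile-then-electrophile addition across a 3-alkoxybenzyne delivers.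

## Retrosynthetic reasoning

**20 ⇒ 19.** The four O–benzyl bonds (three ethers on ring A, one ester on ring C) are cut last. Hydrogenolysis is neutral, so neither aryl ester, the hydroxyquinol nor the decarboxylation-prone acid of 20 sees acid or base. The 2-hydroxyl of ring C is left unprotected throughout because its hydrogen bond to the neighbouring ester carbonyl already masks it.

**19 ⇒ 12 + 17.** The ring A carbonyl–O4(ring B) bond is cut next. Ring A acid 17 is the most oxidation-prone fragment, so it is introduced as late as possible. The forward reaction must acylate the ring B 4-hydroxyl of 12 with a di-ortho-substituted acid without touching the chelated ring C hydroxyl; mixed-anhydride activation through 18 under acidic conditions does this.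

**12 ⇒ 11 ⇒ 7 + 9.** The O–Si bond of 11 is cut to expose O4 of ring B only after the B–C ester is in place; before that the silyl group prevents ring B from acylating itself. The B–C ester is then cut at the ring B carbonyl–O4(ring C) bond, giving acid 7 and benzyl orsellinate 9. In 9 only the 4-hydroxyl is free of hydrogen bonding, so no phenol protection is needed on ring C.

**7 ⇒ 2 + 3 (through 4, 5, 6).** Two skeletal bonds of ring B are cut together: C6–CH3 and C1–CO2H. Both are traced to aryne 5. Grignard reagent 3 puts methyl on the aryne carbon remote from methoxy, and the resulting arylmagnesium 6, which sits next to methoxy, is carboxylated. This cut is preferred because it gives ring B with O2 (methyl ether) and O4 (silyl ether) already different, which is the one thing an orsellinate cannot offer directly. Aryne 5 comes from bromide 2 by removal of the proton between bromine and methoxy (aryllithium 4) and loss of bromide.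

**2 ⇒ 1.** The O–Si bond is cut to give phenol 1, which already carries the 1,3,5-pattern of bromine, methoxy and hydroxyl. The silyl group must be bulky and non-coordinating so that it does not direct metalation to its own side.

**9 ⇒ 8.** The benzyl ester C–O bond is cut to give orsellinic acid 8; the forward step is selective carboxylate alkylation.

**17 ⇒ 16 ⇒ 15 ⇒ 13.** Acid 17 is traced through its methyl ester 16 and triol 15 to methyl orsellinate 13 by cutting the C5–O bond. C5 is para to the 2-hydroxyl of 13, the position an Elbs persulfate oxidation attacks (through aryl sulfate 14). Ring A therefore needs one C–O bond formation, one benzylation and one saponification.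

## Alternatives that were turned down

**Alternative 1:** Ring A is built from acyclic pieces, cut at C1–C6 and C2–C3 back to dimethyl malonate A3 and 3-(benzyloxy)pent-3-en-2-one A2.
- Forward key step: conjugate addition of A3 to A2, then closure of the methyl ketone enolate onto one ester to give cyclohexanedione A1. Dehydrogenation would give methyl 5-(benzyloxy)-2,4-dihydroxy-6-methylbenzoate A4.
- For: the position of O5 is fixed by construction and arrives already distinguished from O2 and O4. On this point it is stronger than step 6 of the chosen route, where the site of oxygenation depends on the para preference of the Elbs reaction.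
- Against: A2 is a β-substituted enone with a donor oxygen on the α-carbon, so it is a poor Michael acceptor. In A1 the benzyloxy group on C5 is allylic in the dienol tautomer and has hydrogen on C6, so loss of the benzyloxy group across C5–C6 aromatises the ring without any oxidant and gives 13, deleting the oxygen the sequence was meant to install. The dehydrogenation therefore has to outrun a downhill elimination.
- Comparison: this alternative only rebuilds ring A, the fragment that three steps from 13 already deliver, and leaves the O2/O4 differentiation of ring B unsolved. The chosen strategy spends its key step on ring B.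

**Alternative 2:** Ring A is cut at C1–C2 and C5–C6 into furan A6, 4-(benzyloxy)-2-(tert-butyldimethylsilyloxy)furan, and ynoate A7, the but-2-ynoate ester of a ring B–C didepside phenol.
- Forward key step: [4+2] cycloaddition, opening of the oxygen bridge at the silyloxy bridgehead and tautomerisation to hydroquinone A5.
- For: it is the most convergent plan. The oxidation-prone ring appears only at the end. The A–B ester is made as an alkynoate ester of an unhindered phenol, so no di-ortho-substituted acid needs activating, which is better than step 9 here. The regiochemistry is electronically matched, since both oxygen donors of A6 make C5 the nucleophilic terminus that meets the β-carbon of the ynoate.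
- Against: the dienophile in A7 is a β-methyl ynoate, weakly activated and hindered, so heat or a Lewis acid would be needed. A6 is in effect a silyl ketene acetal, labile to acid and moisture, and can add stepwise in a vinylogous Mukaiyama–Michael sense to give open-chain butenolide adducts instead of ring A. These conditions would be applied to a substrate that already holds two aryl esters.
- Comparison: A7 presupposes a ring B with O2 methylated and O4 free, so the ring B problem is moved, not solved. The chosen strategy solves it at the start on a small molecule (2) and keeps the late steps to well-understood esterifications.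

**Alternative 3:** Ring B is cut at C1–C6 back to aryl triketo ester A9, made by capture of an acylketene with ring C phenol A10.
- Forward key step: intramolecular aldol condensation of C2 onto the C7 ketone, dehydration and enolisation to give didepside A8.
- For: it is biomimetic, and the B–C ester is formed by ketene trapping, which avoids activating a hindered acid. On that point it is as good as or better than step 4 here.
- Against: A8 emerges with both ring B hydroxyls free and in the wrong reactivity order. The 4-hydroxyl reacts first, so O4 would have to be acylated with the ring A acid and the hydrogen-bonded 2-hydroxyl methylated afterwards under basic conditions in the presence of two aryl esters. In A9 the C5 enol oxygen can lactonise onto the activated aryl ester and expel A10, giving pyranone A11, the classic competitor of polyketide aromatisation. A10 also needs a selectively placed benzyl ether, which costs steps that 9 does not.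
- Comparison: the chosen strategy buys the O2/O4 distinction with the starting material 1 and fixes it in the key step, so no selective methylation is ever needed.

Key step: step 2

## Route

Step 1
Reactants: 1 3-bromo-5-methoxyphenol
Product: 2 1-bromo-3-methoxy-5-(triisopropylsilyloxy)benzene
Conditions: TIPSCl, imidazole, DMF, rt
Reagents that add atoms: triisopropylsilyl chloride, CC(C)[Si](Cl)(C(C)C)C(C)C
Why: Imidazole-promoted silylation of a phenol; the triisopropylsilyl ether is inert to amide bases and Grignard reagents, is too bulky and too weakly coordinating to direct metalation, and can be removed later with fluoride.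

Step 2
Reactants: 2 1-bromo-3-methoxy-5-(triisopropylsilyloxy)benzene, 3 methylmagnesium bromide
Product: 7 2-methoxy-6-methyl-4-(triisopropylsilyloxy)benzoic acid, via aryllithium 4 (not isolated), via aryne 5 (not isolated), via arylmagnesium bromide 6 (not isolated)
Conditions: MeMgBr (3.5 equiv), THF, −78 °C; LiTMP (1.5 equiv) added slowly, −78 °C → rt; CO2 (g), −20 °C → rt; 1 M HCl, 0 °C
Reagents that add atoms: methylmagnesium bromide (3), C[Mg]Br; carbon dioxide, O=C=O
Why: The amide base removes the proton flanked by bromine and methoxy to give aryllithium 4 (in part its magnesium counterpart after metal exchange with the Grignard reagent), and loss of bromide on warming gives aryne 5. The methyl–magnesium bond then adds across the strained triple bond with methyl on the carbon remote from methoxy, so the carbanion of 6 lies next to the inductively stabilising, chelating methoxy oxygen, and CO2 carboxylates it. The closest known reaction type is carbomagnesiation of a 3-alkoxybenzyne by a Grignard reagent with electrophilic trapping of the 2-alkoxyarylmagnesium. No ring is closed and no stereocentre is formed. The first selectivity needed is the site of deprotonation: methoxy coordinates lithium and the proton beside it is unhindered, whereas the proton beside the silyloxy group is shielded by the triisopropylsilyl group, whose oxygen is a poor ligand. Both conceivable arynes would take methyl on the former C–Br carbon, so this selectivity alone decides where the carboxyl ends up. The second selectivity is the direction of addition, which is set by the inductive distortion of the aryne by the adjacent methoxy group; the silyloxy group two carbons further on is too remote to reverse it. Having the Grignard reagent in excess before the base is added means the aryne is trapped as it forms, which limits amide addition and aryne self-coupling.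

Step 3
Reactants: 8 orsellinic acid
Product: 9 benzyl orsellinate (benzyl 2,4-dihydroxy-6-methylbenzoate)
Conditions: BnBr, KHCO3, DMF, rt
Reagents that add atoms: benzyl bromide, BrCc1ccccc1
Why: Carboxylate O-alkylation; bicarbonate deprotonates the acid but not the phenols, so only the ester forms, and the low temperature avoids decarboxylation of this β-resorcylic acid.

Step 4
Reactants: 7 2-methoxy-6-methyl-4-(triisopropylsilyloxy)benzoic acid, 9 benzyl orsellinate
Product: 11 benzyl 2-hydroxy-4-{[2-methoxy-6-methyl-4-(triisopropylsilyloxy)benzoyl]oxy}-6-methylbenzoate, via mixed anhydride 10 (not isolated)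
Conditions: (CF3CO)2O, toluene, 0 °C → rt
Reagents that add atoms: none
Why: Mixed-anhydride esterification, the classical depside coupling: the hindered, electron-rich acid forms aroyl trifluoroacetate 10, which acylates the 4-hydroxyl of 9, the only phenol not tied up in a hydrogen bond to the ester carbonyl. The aryl silyl ether and the benzyl ester should tolerate trifluoroacetic acid at room temperature.

Step 5
Reactants: 11 benzyl 2-hydroxy-4-{[2-methoxy-6-methyl-4-(triisopropylsilyloxy)benzoyl]oxy}-6-methylbenzoate
Product: 12 benzyl 2-hydroxy-4-[(4-hydroxy-2-methoxy-6-methylbenzoyl)oxy]-6-methylbenzoate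
Conditions: TBAF, AcOH (1:1), THF, 0 °C
Reagents that add atoms: none
Why: Fluoride cleavage of an aryl silyl ether; the acetic acid buffer protonates the phenoxide as it forms, so it cannot attack the aryl ester by acyl transfer.

Step 6
Reactants: 13 methyl orsellinate (methyl 2,4-dihydroxy-6-methylbenzoate)
Product: 15 methyl 2,4,5-trihydroxy-6-methylbenzoate, via aryl sulfate 14 (not isolated)
Conditions: K2S2O8, aq. KOH, 0 → 20 °C, N2; then aq. HCl, 80 °C
Reagents that add atoms: potassium peroxydisulfate, [K+].[K+].[O-]S(=O)(=O)OOS(=O)(=O)[O-]
Why: Elbs persulfate oxidation: the phenolate attacks the peroxide oxygen through C5, which is para to the 2-oxygen and ortho to the 4-oxygen, while the position para to the 4-oxygen is blocked by the ester. Aryl sulfate 14 is deactivated against further oxidation and is hydrolysed by acid with S–O cleavage; the hindered, chelated methyl ester should survive both stages.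

Step 7
Reactants: 15 methyl 2,4,5-trihydroxy-6-methylbenzoate
Product: 16 methyl 2,4,5-tris(benzyloxy)-6-methylbenzoate
Conditions: BnBr (excess), K2CO3, degassed DMF, 60 °C, N2
Reagents that add atoms: benzyl bromide, BrCc1ccccc1
Why: Williamson ether synthesis on all three phenols; warming is needed for the hydrogen-bonded 2-hydroxyl, and air is excluded because the hydroxyquinol anion oxidises easily.

Step 8
Reactants: 16 methyl 2,4,5-tris(benzyloxy)-6-methylbenzoate
Product: 17 2,4,5-tris(benzyloxy)-6-methylbenzoic acid
Conditions: KOH, DMSO–H2O, 90 °C; then aq. HCl, 0 °C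
Reagents that add atoms: potassium hydroxide, [K+].[OH-]
Why: Saponification of a di-ortho-substituted benzoate, which needs poorly solvated hydroxide in DMSO; benzyl aryl ethers are inert to these conditions, and cold acidification avoids decarboxylation of the electron-rich acid.

Step 9
Reactants: 12 benzyl 2-hydroxy-4-[(4-hydroxy-2-methoxy-6-methylbenzoyl)oxy]-6-methylbenzoate, 17 2,4,5-tris(benzyloxy)-6-methylbenzoic acid
Product: 19 benzyl 2-hydroxy-4-({2-methoxy-6-methyl-4-[2,4,5-tris(benzyloxy)-6-methylbenzoyloxy]benzoyl}oxy)-6-methylbenzoate, via mixed anhydride 18 (not isolated)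
Conditions: (CF3CO)2O, toluene, 0 °C → rt
Reagents that add atoms: none
Why: The same mixed-anhydride esterification as in step 4: aroyl trifluoroacetate 18 acylates the ring B 4-hydroxyl of 12, which is the only phenol not locked in a hydrogen bond, while the chelated and flanked ring C 2-hydroxyl should stay free. The acidic medium avoids the phenoxide-mediated acyl transfer that base would cause.

Step 10
Reactants: 19 benzyl 2-hydroxy-4-({2-methoxy-6-methyl-4-[2,4,5-tris(benzyloxy)-6-methylbenzoyloxy]benzoyl}oxy)-6-methylbenzoate
Product: 20 target
Conditions: H2 (1 atm), Pd/C, EtOAc, rt; work-up under argon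
Reagents that add atoms: none
Why: Hydrogenolysis removes the three benzyl ethers and the benzyl ester in one neutral operation; aryl esters, the methyl ether and the aromatic rings are not touched, and no heat or base is applied that could decarboxylate ring C or oxidise ring A.

## Compound list

1 | 3-bromo-5-methoxyphenol | COc1cc(O)cc(Br)c1 | starting material
2 | 1-bromo-3-methoxy-5-(triisopropylsilyloxy)benzene | COc1cc(Br)cc(O[Si](C(C)C)(C(C)C)C(C)C)c1 | intermediate
3 | methylmagnesium bromide | C[Mg]Br | starting material
4 | [2-bromo-6-methoxy-4-(triisopropylsilyloxy)phenyl]lithium | COc1cc(O[Si](C(C)C)(C(C)C)C(C)C)cc(Br)c1[Li] | intermediate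
5 | 3-methoxy-5-(triisopropylsilyloxy)benzyne | COC1=CC(O[Si](C(C)C)(C(C)C)C(C)C)=CC#C1 | intermediate
6 | [2-methoxy-6-methyl-4-(triisopropylsilyloxy)phenyl]magnesium bromide | COc1cc(O[Si](C(C)C)(C(C)C)C(C)C)cc(C)c1[Mg]Br | intermediate
7 | 2-methoxy-6-methyl-4-(triisopropylsilyloxy)benzoic acid | COc1cc(O[Si](C(C)C)(C(C)C)C(C)C)cc(C)c1C(=O)O | intermediate
8 | orsellinic acid (2,4-dihydroxy-6-methylbenzoic acid) | Cc1cc(O)cc(O)c1C(=O)O | starting material
9 | benzyl orsellinate (benzyl 2,4-dihydroxy-6-methylbenzoate) | Cc1cc(O)cc(O)c1C(=O)OCc1ccccc1 | intermediate
10 | 2-methoxy-6-methyl-4-(triisopropylsilyloxy)benzoic trifluoroacetic anhydride | COc1cc(O[Si](C(C)C)(C(C)C)C(C)C)cc(C)c1C(=O)OC(=O)C(F)(F)F | intermediate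
11 | benzyl 2-hydroxy-4-{[2-methoxy-6-methyl-4-(triisopropylsilyloxy)benzoyl]oxy}-6-methylbenzoate | COc1cc(O[Si](C(C)C)(C(C)C)C(C)C)cc(C)c1C(=O)Oc1cc(C)c(C(=O)OCc2ccccc2)c(O)c1 | intermediate
12 | benzyl 2-hydroxy-4-[(4-hydroxy-2-methoxy-6-methylbenzoyl)oxy]-6-methylbenzoate | COc1cc(O)cc(C)c1C(=O)Oc1cc(C)c(C(=O)OCc2ccccc2)c(O)c1 | intermediate
13 | methyl orsellinate (methyl 2,4-dihydroxy-6-methylbenzoate) | COC(=O)c1c(C)cc(O)cc1O | starting material
14 | potassium 4,6-dihydroxy-3-(methoxycarbonyl)-2-methylphenyl sulfate | COC(=O)c1c(C)c(OS(=O)(=O)[O-])c(O)cc1O.[K+] | intermediate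
15 | methyl 2,4,5-trihydroxy-6-methylbenzoate | COC(=O)c1c(C)c(O)c(O)cc1O | intermediate
16 | methyl 2,4,5-tris(benzyloxy)-6-methylbenzoate | COC(=O)c1c(C)c(OCc2ccccc2)c(OCc2ccccc2)cc1OCc1ccccc1 | intermediate
17 | 2,4,5-tris(benzyloxy)-6-methylbenzoic acid | Cc1c(C(=O)O)c(OCc2ccccc2)cc(OCc2ccccc2)c1OCc1ccccc1 | intermediate
18 | 2,4,5-tris(benzyloxy)-6-methylbenzoic trifluoroacetic anhydride | Cc1c(C(=O)OC(=O)C(F)(F)F)c(OCc2ccccc2)cc(OCc2ccccc2)c1OCc1ccccc1 | intermediate
19 | benzyl 2-hydroxy-4-({2-methoxy-6-methyl-4-[2,4,5-tris(benzyloxy)-6-methylbenzoyloxy]benzoyl}oxy)-6-methylbenzoate | COc1cc(OC(=O)c2c(OCc3ccccc3)cc(OCc3ccccc3)c(OCc3ccccc3)c2C)cc(C)c1C(=O)Oc1cc(C)c(C(=O)OCc2ccccc2)c(O)c1 | intermediate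
20 | 2-hydroxy-4-{[2-methoxy-6-methyl-4-(2,4,5-trihydroxy-6-methylbenzoyloxy)benzoyl]oxy}-6-methylbenzoic acid | COc1cc(OC(=O)c2c(O)cc(O)c(O)c2C)cc(C)c1C(=O)Oc1cc(C)c(C(=O)O)c(O)c1 | target

## Step count and risk

Total: 10 steps. Longest linear sequence: 6 steps (1, 2, 4, 5, 9, 10) from 3-bromo-5-methoxyphenol. The ring A branch (steps 6, 7, 8) and the ring C branch (step 3) join it at steps 9 and 4.

**Step 2 (key step).**
- What may go wrong: metalation at the wrong site, either beside the silyloxy group, which would place the carboxyl next to the silyl ether, or between the two oxygens, which would give a non-eliminating arylmetal that is simply carboxylated. The aryne may also be captured by the amide, by tetramethylpiperidine or by an arylmetal in place of the methyl nucleophile, and mixed lithium–magnesium ate species may cause bromine–metal exchange.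
- Fallback, from 9 back to 7: benzyl orsellinate 9 would be silylated at its free 4-hydroxyl (TIPSCl, imidazole, DMF) to benzyl 2-hydroxy-6-methyl-4-(triisopropylsilyloxy)benzoate F1. The hydrogen-bonded 2-hydroxyl would then be methylated under Mitsunobu conditions (MeOH, PPh3, DIAD, THF) to benzyl 2-methoxy-6-methyl-4-(triisopropylsilyloxy)benzoate F2. Hydrogenolysis of the benzyl ester (H2, Pd/C, EtOAc) would give 7. Ring B would then come from orsellinic acid by functional-group changes and no aryne would be used.

**Step 6.**
- What may go wrong: incomplete conversion, which is typical of persulfate oxidations; attack at the carbon between the two hydroxyls; and oxidation of the hydroxyquinol to a quinone during sulfate hydrolysis.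
- Fallback, from 13 back to 16: methyl orsellinate 13 would be bis-benzylated (BnBr, K2CO3, DMF) to methyl 2,4-bis(benzyloxy)-6-methylbenzoate F3. Bromination with N-bromosuccinimide in MeCN is expected at C5, which is para to the 2-benzyloxy group and less crowded than the carbon between the two ethers, giving methyl 2,4-bis(benzyloxy)-5-bromo-6-methylbenzoate F4. Miyaura borylation (bis(pinacolato)diboron, PdCl2(dppf) or Pd(OAc)2 with SPhos, KOAc, dioxane, 90 °C) would give methyl 2,4-bis(benzyloxy)-6-methyl-5-(4,4,5,5-tetramethyl-1,3,2-dioxaborolan-2-yl)benzoate F5. Oxidation (H2O2, NaOH, THF–H2O, 0 °C) would give methyl 2,4-bis(benzyloxy)-5-hydroxy-6-methylbenzoate F6, and benzylation of F6 (BnBr, K2CO3, DMF) would give 16. The free hydroxyquinol is never handled on this path.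

**Step 9.**
- What may go wrong: competing acylation of the chelated ring C hydroxyl, acid-promoted migration of the existing B–C acyl group between phenols, and loss of the benzyl group ortho to the acylium centre.
- Fallback, from 7 back to 19, with the order of assembly reversed: acid 7 would be alkylated (allyl bromide, KHCO3, DMF) to allyl 2-methoxy-6-methyl-4-(triisopropylsilyloxy)benzoate F8 and desilylated (TBAF, AcOH, THF) to allyl 4-hydroxy-2-methoxy-6-methylbenzoate F9. F9 has only one phenol, and esterification with 17 ((CF3CO)2O, toluene) would give allyl 2-methoxy-6-methyl-4-[2,4,5-tris(benzyloxy)-6-methylbenzoyloxy]benzoate F10. Deallylation with zerovalent palladium (Pd(PPh3)4, morpholine, THF) would give 2-methoxy-6-methyl-4-[2,4,5-tris(benzyloxy)-6-methylbenzoyloxy]benzoic acid F11. Coupling F11 with 9 ((CF3CO)2O, toluene), where only the free 4-hydroxyl reacts, would give 19.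

**Step 4.**
- What may go wrong: loss of the silyl group in trifluoroacetic acid, followed by self-acylation of ring B, or sluggish reaction of the hindered acid.
- Fallback, from 7 back to 11: acid 7 would be converted under neutral conditions (1-chloro-N,N,2-trimethylprop-1-en-1-amine, CH2Cl2, 0 °C) into 2-methoxy-6-methyl-4-(triisopropylsilyloxy)benzoyl chloride F7. F7 would be coupled with 9 under basic conditions (Et3N, catalytic 4-dimethylaminopyridine, CH2Cl2, 0 °C), where the more acidic, non-chelated 4-hydroxyl of 9 is acylated, to give 11. No strong acid touches the silyl ether on this path.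

## Further compounds

F1 | step 2 | benzyl 2-hydroxy-6-methyl-4-(triisopropylsilyloxy)benzoate | Cc1cc(O[Si](C(C)C)(C(C)C)C(C)C)cc(O)c1C(=O)OCc1ccccc1
F2 | step 2 | benzyl 2-methoxy-6-methyl-4-(triisopropylsilyloxy)benzoate | COc1cc(O[Si](C(C)C)(C(C)C)C(C)C)cc(C)c1C(=O)OCc1ccccc1
F3 | step 6 | methyl 2,4-bis(benzyloxy)-6-methylbenzoate | COC(=O)c1c(OCc2ccccc2)cc(OCc2ccccc2)cc1C
F4 | step 6 | methyl 2,4-bis(benzyloxy)-5-bromo-6-methylbenzoate | COC(=O)c1c(OCc2ccccc2)cc(OCc2ccccc2)c(Br)c1C
F5 | step 6 | methyl 2,4-bis(benzyloxy)-6-methyl-5-(4,4,5,5-tetramethyl-1,3,2-dioxaborolan-2-yl)benzoate | COC(=O)c1c(OCc2ccccc2)cc(OCc2ccccc2)c(B2OC(C)(C)C(C)(C)O2)c1C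
F6 | step 6 | methyl 2,4-bis(benzyloxy)-5-hydroxy-6-methylbenzoate | COC(=O)c1c(OCc2ccccc2)cc(OCc2ccccc2)c(O)c1C
F7 | step 4 | 2-methoxy-6-methyl-4-(triisopropylsilyloxy)benzoyl chloride | COc1cc(O[Si](C(C)C)(C(C)C)C(C)C)cc(C)c1C(Cl)=O
F8 | step 9 | allyl 2-methoxy-6-methyl-4-(triisopropylsilyloxy)benzoate | C=CCOC(=O)c1c(C)cc(O[Si](C(C)C)(C(C)C)C(C)C)cc1OC
F9 | step 9 | allyl 4-hydroxy-2-methoxy-6-methylbenzoate | C=CCOC(=O)c1c(C)cc(O)cc1OC
F10 | step 9 | allyl 2-methoxy-6-methyl-4-[2,4,5-tris(benzyloxy)-6-methylbenzoyloxy]benzoate | C=CCOC(=O)c1c(C)cc(OC(=O)c2c(OCc3ccccc3)cc(OCc3ccccc3)c(OCc3ccccc3)c2C)cc1OC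
F11 | step 9 | 2-methoxy-6-methyl-4-[2,4,5-tris(benzyloxy)-6-methylbenzoyloxy]benzoic acid | COc1cc(OC(=O)c2c(OCc3ccccc3)cc(OCc3ccccc3)c(OCc3ccccc3)c2C)cc(C)c1C(=O)O
A1 | alternative 1 | methyl 5-(benzyloxy)-6-methyl-2,4-dioxocyclohexane-1-carboxylate (diastereomer mixture) | COC(=O)C1C(C)C(OCc2ccccc2)C(=O)CC1=O
A2 | alternative 1 | 3-(benzyloxy)pent-3-en-2-one | CC=C(OCc1ccccc1)C(C)=O
A3 | alternative 1 | dimethyl malonate | COC(=O)CC(=O)OC
A4 | alternative 1 | methyl 5-(benzyloxy)-2,4-dihydroxy-6-methylbenzoate | COC(=O)c1c(C)c(OCc2ccccc2)c(O)cc1O
A5 | alternative 2 | 4-O-benzyl ring A tridepside with ring C benzyl ether and benzyl ester | COc1cc(OC(=O)c2c(O)cc(OCc3ccccc3)c(O)c2C)cc(C)c1C(=O)Oc1cc(C)c(C(=O)OCc2ccccc2)c(OCc2ccccc2)c1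
A6 | alternative 2 | 4-(benzyloxy)-2-(tert-butyldimethylsilyloxy)furan | CC(C)(C)[Si](C)(C)Oc1cc(OCc2ccccc2)co1
A7 | alternative 2 | benzyl 2-(benzyloxy)-4-{[4-(but-2-ynoyloxy)-2-methoxy-6-methylbenzoyl]oxy}-6-methylbenzoate | CC#CC(=O)Oc1cc(C)c(C(=O)Oc2cc(C)c(C(=O)OCc3ccccc3)c(OCc3ccccc3)c2)c(OC)c1
A8 | alternative 3 | benzyl 2-(benzyloxy)-4-(2,4-dihydroxy-6-methylbenzoyloxy)-6-methylbenzoate | Cc1cc(O)cc(O)c1C(=O)Oc1cc(C)c(C(=O)OCc2ccccc2)c(OCc2ccccc2)c1
A9 | alternative 3 | benzyl 2-(benzyloxy)-6-methyl-4-(3,5,7-trioxooctanoyloxy)benzoate | CC(=O)CC(=O)CC(=O)CC(=O)Oc1cc(C)c(C(=O)OCc2ccccc2)c(OCc2ccccc2)c1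
A10 | alternative 3 | benzyl 2-(benzyloxy)-4-hydroxy-6-methylbenzoate | Cc1cc(O)cc(OCc2ccccc2)c1C(=O)OCc1ccccc1
A11 | alternative 3 | 4-hydroxy-6-(2-oxopropyl)-2H-pyran-2-one | CC(=O)Cc1cc(O)cc(=O)o1
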